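**Retrosynthetic overview**
1. Last disconnection: the chromanone ring (O-2′–C-8 bond) is closed by an oxidative, dearomatising phenol C–O coupling of a hexaphenol. The same event creates the spiro stereocentre and the cyclohexa-2,5-dienone.
2. Enabling feature: in ring A of the afzelechin unit, C-8 is para to the C-5 hydroxyl and already bears Cα. The 2′-OH of the aroyl ring lies six atoms away (O–C2′–C1′–C(=O)–Cα–C8) on the face fixed by the Cα stereocentre, so only a cis-fused closure is possible, which gives the trans Cα–OH/C8–O-aryl relation of the target.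
3. Dihydrofuran ring: the C-7 hydroxyl opens an enantioenriched α-aryl chalcone epoxide at Cβ (5-endo, inversion) after desilylation.
4. Carbon skeleton: Shi epoxidation of an (E)-α-aryl enone ⇐ aldol condensation with 4-(benzyloxy)benzaldehyde ⇐ palladium-catalysed α-arylation of 2′,4′,6′-tris(benzyloxy)acetophenone with silyl-protected 8-bromoafzelechin.
5. Ring order: afzelechin rings (chiral pool) and the aryl rings are bought; the dihydrofuran ring forms in step 7; the chromanone ring forms last, in step 8.

Key step: step 8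

Assumption: (+)-afzelechin [(2R,3S)] is taken as a purchasable chiral-pool material that supplies both flavan stereocentres unchanged.
Locants: afzelechin unit O-1 to C-8a and 4′ on its aryl ring; Cα = carbon bonded to C-8; Cβ = benzylic carbon bonded to O-7; 1′–6′ = aroyl ring. TBS = tert-butyldimethylsilyl, Bn = benzyl. CIP descriptors at Cα change along the route only because substituent priorities change.

**Step 1**
Reactants: 1 (+)-afzelechin
Product: 2 3,5,7,4′-tetra-O-TBS-afzelechin
Conditions: TBSCl (6 equiv), imidazole (10 equiv), DMAP (cat.), DMF, 40 °C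
Reagents that add atoms: tert-butyldimethylsilyl chloride, CC(C)(C)[Si](C)(C)Cl
Why: Standard silyl ether formation caps the three phenols and the secondary alcohol so that the later enolate, peroxide and palladium chemistry meets no acidic O–H, and no stereocentre is touched.

**Step 2**
Reactants: 2 3,5,7,4′-tetra-O-TBS-afzelechin
Product: 3 8-bromo-3,5,7,4′-tetra-O-TBS-afzelechin
Conditions: NBS (1.05 equiv), CH2Cl2, −78 → −20 °C
Reagents that add atoms: N-bromosuccinimide, O=C1CCC(=O)N1Br
Why: Electrophilic aromatic bromination of the activated ring A should go to C-8, which is flanked by one silyloxy group and the pyran oxygen, whereas C-6 is shielded by two OTBS groups, as is usual for O-protected flavan-3-ols.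

**Step 3**
Reactants: 4 2′,4′,6′-trihydroxyacetophenone
Product: 5 2′,4′,6′-tris(benzyloxy)acetophenone
Conditions: BnBr (3.6 equiv), K2CO3, DMF, 80 °C
Reagents that add atoms: benzyl bromide, BrCc1ccccc1
Why: Williamson etherification of all three phenols, the warm polar conditions being needed for the two hydrogen-bonded ortho hydroxyls.

**Step 4**
Reactants: 3 8-bromo-3,5,7,4′-tetra-O-TBS-afzelechin; 5 2′,4′,6′-tris(benzyloxy)acetophenone
Product: 6 deoxybenzoin 2-(3,5,7,4′-tetra-O-TBS-afzelechin-8-yl)-1-[2,4,6-tris(benzyloxy)phenyl]ethanone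
Conditions: 5 (1.5 equiv), Pd2(dba)3 (2.5 mol%), XPhos (10 mol%), K3PO4, toluene, 90 °C
Reagents that add atoms: none
Why: Palladium-catalysed ketone α-arylation (oxidative addition of the aryl bromide to zerovalent palladium, exchange with the potassium enolate of the methyl ketone, reductive elimination) should form the C8–CH2 bond, with the weak base K3PO4 sparing the aryl silyl ethers and the bulky biaryl phosphine coping with the di-ortho-substituted bromide.

**Step 5**
Reactants: 6 deoxybenzoin; 7 4-(benzyloxy)benzaldehyde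
Product: 8 (E)-3-[4-(benzyloxy)phenyl]-2-(3,5,7,4′-tetra-O-TBS-afzelechin-8-yl)-1-[2,4,6-tris(benzyloxy)phenyl]prop-2-en-1-one (aroyl trans to the 4-benzyloxyphenyl group)
Conditions: piperidine (0.3 equiv), AcOH (0.3 equiv), toluene, reflux, Dean–Stark
Reagents that add atoms: none
Why: Knoevenagel-type aldol condensation of the activated deoxybenzoin methylene with the aldehyde, driven by water removal, should give the thermodynamically preferred E isomer with the aroyl group trans to the β-aryl group, as in α-aryl chalcones.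

**Step 6**
Reactants: 8 (E)-α-aryl enone
Product: 9 (2S,3R)-epoxy ketone [(2S,3R)-3-[4-(benzyloxy)phenyl]-2-(3,5,7,4′-tetra-O-TBS-afzelechin-8-yl)oxiran-2-yl][2,4,6-tris(benzyloxy)phenyl]methanone
Conditions: D-fructose-derived Shi ketone (0.5 equiv), KHSO5 (as 2KHSO5·KHSO4·K2SO4), K2CO3, Bu4NHSO4, MeCN/CH2(OMe)2/aq. Na2B4O7 buffer (pH 10.5), 0 °C
Reagents that add atoms: potassium peroxymonosulfate, [K+].[O-]S(=O)(=O)OO
Why: Shi epoxidation transfers oxygen from the chiral dioxirane stereospecifically (E geometry kept), and with the trans aroyl/aryl pair read like trans-stilbene in the spiro transition state the D-fructose-derived ketone should give the (2S,3R)-oxirane under reagent control, the afzelechin stereocentres being too remote to interfere.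

**Step 7**
Reactants: 9 (2S,3R)-epoxy ketone
Product: 11 dihydrofuranol tetrabenzyl ether, via desilylated epoxy ketone 10 (not isolated)
Conditions: TBAF (6 equiv), AcOH (3 equiv), THF, 0 °C → rt
Reagents that add atoms: none
Why: Buffered fluoride cleaves the four silyl ethers and the freed C-7 hydroxyl then opens the strained epoxide at its benzylic carbon in a 5-endo, SN2-type cycloetherification (the known 2-hydroxystilbene oxide to 2-aryl-2,3-dihydrobenzofuran-3-ol closure) with inversion, which sets Cβ as S with the aryl group cis to the tertiary hydroxyl, while the benzyl ethers keep the aroyl oxygens and the 4-oxyphenyl group out of the reaction.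

**Step 8**
Reactants: 11 dihydrofuranol tetrabenzyl ether
Product: 13 genkwanol B, via hexaphenol 12 (not isolated)
Conditions: H2 (1 atm), Pd/C, EtOAc/MeOH, rt; filter under Ar, concentrate below 25 °C; then PhI(OAc)2 (1.05 equiv), CF3CH2OH/MeCN (1:1), −40 °C; aq. NaHCO3/Na2S2O3
Reagents that add atoms: none
Why: Hydrogenolysis frees the four benzyl-protected phenols under neutral conditions and the acid-sensitive hexaphenol is oxidised at once: ligand exchange of the C-5 phenol at trivalent iodine and loss of iodobenzene give a phenoxonium ion with its positive charge at C-8 (para to O-5, flanked by O-7 and O-1), which the hydrogen-bonded 2′-hydroxyl of the aroyl ring captures before proton loss leaves the cross-conjugated dienone. The closest known reaction type is the phenolic oxidative C–O coupling that turns 2-hydroxybenzophenones into spiro-cyclohexadienone aryl ethers (grisan-type dienones), run here as a hypervalent-iodine dearomative spiroetherification of a para-substituted phenol. The chromanone ring closes in a 6-exo-trig mode, the oxygen adding to the cationic ring carbon C-8 whose π-system lies outside the new ring. The new spiro stereocentre C-8 (S) is controlled by Cα: the aroyl tether is held on one face of the dihydrofuran, so only the cis-fused five/six junction with O-2′ anti to the tertiary hydroxyl can form. The step needs chemoselectivity for the ring A phenol over the two 4-hydroxyphenyl groups and the acyl-deactivated phloroglucinol ring, which the higher electron density of ring A, one equivalent of oxidant and −40 °C should secure, and para- over ortho-capture, which the intramolecular six-membered delivery secures.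

**Compound list**
1 | (+)-afzelechin, (2R,3S)-2-(4-hydroxyphenyl)chromane-3,5,7-triol | Oc1cc(O)c2C[C@H](O)[C@@H](c3ccc(O)cc3)Oc2c1 | starting material
2 | 3,5,7,4′-tetra-O-TBS-afzelechin | CC(C)(C)[Si](C)(C)Oc1cc(O[Si](C)(C)C(C)(C)C)c2C[C@H](O[Si](C)(C)C(C)(C)C)[C@@H](c3ccc(O[Si](C)(C)C(C)(C)C)cc3)Oc2c1 | intermediate
3 | 8-bromo-3,5,7,4′-tetra-O-TBS-afzelechin | CC(C)(C)[Si](C)(C)Oc1cc(O[Si](C)(C)C(C)(C)C)c2C[C@H](O[Si](C)(C)C(C)(C)C)[C@@H](c3ccc(O[Si](C)(C)C(C)(C)C)cc3)Oc2c1Br | intermediate
4 | 2′,4′,6′-trihydroxyacetophenone | CC(=O)c1c(O)cc(O)cc1O | starting material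
5 | 2′,4′,6′-tris(benzyloxy)acetophenone | CC(=O)c1c(OCc2ccccc2)cc(OCc2ccccc2)cc1OCc1ccccc1 | intermediate
6 | deoxybenzoin, 2-(3,5,7,4′-tetra-O-TBS-afzelechin-8-yl)-1-[2,4,6-tris(benzyloxy)phenyl]ethanone | CC(C)(C)[Si](C)(C)Oc1cc(O[Si](C)(C)C(C)(C)C)c2C[C@H](O[Si](C)(C)C(C)(C)C)[C@@H](c3ccc(O[Si](C)(C)C(C)(C)C)cc3)Oc2c1CC(=O)c1c(OCc2ccccc2)cc(OCc2ccccc2)cc1OCc1ccccc1 | intermediate
7 | 4-(benzyloxy)benzaldehyde | O=Cc1ccc(OCc2ccccc2)cc1 | starting material
8 | (E)-α-aryl enone (aroyl trans to the 4-benzyloxyphenyl group) | O=C(c1c(OCc2ccccc2)cc(OCc2ccccc2)cc1OCc1ccccc1)/C(c1c(O[Si](C)(C)C(C)(C)C)cc(O[Si](C)(C)C(C)(C)C)c2c1O[C@H](c1ccc(O[Si](C)(C)C(C)(C)C)cc1)[C@@H](O[Si](C)(C)C(C)(C)C)C2)=C/c1ccc(OCc2ccccc2)cc1 | intermediate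
9 | (2S,3R)-epoxy ketone (oxirane C-2 bears the aroyl group and the afzelechin-8-yl group, C-3 bears H and 4-benzyloxyphenyl) | O=C(c1c(OCc2ccccc2)cc(OCc2ccccc2)cc1OCc1ccccc1)[C@@]1(c2c(O[Si](C)(C)C(C)(C)C)cc(O[Si](C)(C)C(C)(C)C)c3c2O[C@H](c2ccc(O[Si](C)(C)C(C)(C)C)cc2)[C@@H](O[Si](C)(C)C(C)(C)C)C3)O[C@@H]1c1ccc(OCc2ccccc2)cc1 | intermediate
10 | desilylated epoxy ketone (same (2S,3R)-oxirane; afzelechin 3-, 5-, 7- and 4′-OH free) | O=C(c1c(OCc2ccccc2)cc(OCc2ccccc2)cc1OCc1ccccc1)[C@@]1(c2c(O)cc(O)c3c2O[C@H](c2ccc(O)cc2)[C@@H](O)C3)O[C@@H]1c1ccc(OCc2ccccc2)cc1 | intermediate (not isolated)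
11 | dihydrofuranol tetrabenzyl ether: afzelechin with a 2,3-dihydrofuran fused at O-7/C-8; Cβ (S) bears H and 4-(benzyloxy)phenyl, Cα (S) bears OH and the 2,4,6-tris(benzyloxy)benzoyl group, aryl cis to OH; 3-, 5- and 4′-OH free | Oc1cc2O[C@@H](c3ccc(OCc4ccccc4)cc3)[C@](O)(C(=O)c3c(OCc4ccccc4)cc(OCc4ccccc4)cc3OCc3ccccc3)c2c2c1C[C@H](O)[C@@H](c1ccc(O)cc1)O2 | intermediate
12 | hexaphenol: 11 without its four benzyl groups (2,4,6-trihydroxybenzoyl and 4-hydroxyphenyl) | Oc1cc2O[C@@H](c3ccc(O)cc3)[C@](O)(C(=O)c3c(O)cc(O)cc3O)c2c2c1C[C@H](O)[C@@H](c1ccc(O)cc1)O2 | intermediate (not isolated)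
13 | genkwanol B (spiro C-8 S, Cα R, Cβ S, afzelechin C-2 R, C-3 S) | O=C1C=C2O[C@@H](c3ccc(O)cc3)[C@]3(O)C(=O)c4c(O)cc(O)cc4O[C@]23C2=C1C[C@H](O)[C@@H](c1ccc(O)cc1)O2 | target

**Totals**
Total step count: 8. Longest linear sequence: 7 steps (steps 1, 2, 4, 5, 6, 7, 8).

**Three steps most likely to fail**

1. Step 8. What may go wrong: unselective oxidation, in which the two 4-hydroxyphenyl groups or the acylphloroglucinol ring are oxidised alongside ring A, or loss of water from the free hexaphenol to the benzofuran before the oxidant acts. The fallback sets out from 11 and comes back at 13. Chelation-controlled cleavage of one benzyl ether ortho to the ketone with MgBr2·OEt2 (toluene/Et2O, rt) should give the 2′-phenol F1. PhI(OAc)2 in CF3CH2OH at −40 °C then meets a single phloroglucinol-type free phenol (ring A) and should close the chromanone to tri-O-benzyl genkwanol B F2. BCl3 with pentamethylbenzene (CH2Cl2, −78 °C) should then remove the three benzyl groups without hydrogen and give 13.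

2. Step 6. What may go wrong: oxygen transfer to the hindered, acyl-bearing trisubstituted alkene is slower than decomposition of the ketone catalyst, or facial selectivity is poor. The fallback sets out from 8 and comes back at 9. Weitz–Scheffer epoxidation (t-BuOOH, DBU, toluene, 0 °C → rt), which attacks the open β-carbon as a nucleophile, should give 9 together with its diastereomer, the (2R,3S)-epoxy ketone F3. Because the afzelechin stereocentres make the two epoxides diastereomers, they are separated by preparative HPLC and 9 is carried on, so stereocontrol comes from separation in place of reagent control.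

3. Step 5. What may go wrong: the aldol addition at the doubly flanked methylene stalls or reverts, so that no enone or a mixture of alkene isomers results. The fallback sets out from 3 (with 5 and 7) and comes back at 8. Claisen–Schmidt condensation of 5 with 7 (KOH, EtOH) should give chalcone F4. Pyridinium tribromide should add bromine to the enone double bond to give the erythro dibromide F5, and Et3N should eliminate HBr to the (Z)-α-bromochalcone F6. Miyaura borylation of 3 (B2pin2, Pd(dppf)Cl2, KOAc, dioxane) should give the 8-pinacolboronate F7. Suzuki–Miyaura coupling of F7 with F6 (Pd(OAc)2, SPhos, K3PO4, toluene/H2O) should replace bromine with retention of alkene geometry and give 8, so the enone is made by cross-coupling in place of condensation and step 4 is not needed.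

**Further compounds**
F1 | step 8 | 2′-phenol: 11 with the benzyl group on one ortho oxygen of the aroyl ring removed | Oc1cc2O[C@@H](c3ccc(OCc4ccccc4)cc3)[C@](O)(C(=O)c3c(O)cc(OCc4ccccc4)cc3OCc3ccccc3)c2c2c1C[C@H](O)[C@@H](c1ccc(O)cc1)O2
F2 | step 8 | tri-O-benzyl genkwanol B (benzyl on the 4-oxyphenyl group at Cβ and on the two free oxygens of the chromanone aryl ring) | O=C1C=C2O[C@@H](c3ccc(OCc5ccccc5)cc3)[C@]3(O)C(=O)c4c(OCc5ccccc5)cc(OCc5ccccc5)cc4O[C@]23C2=C1C[C@H](O)[C@@H](c1ccc(O)cc1)O2
F3 | step 6 | (2R,3S)-epoxy ketone, diastereomer of 9 | O=C(c1c(OCc2ccccc2)cc(OCc2ccccc2)cc1OCc1ccccc1)[C@]1(c2c(O[Si](C)(C)C(C)(C)C)cc(O[Si](C)(C)C(C)(C)C)c3c2O[C@H](c2ccc(O[Si](C)(C)C(C)(C)C)cc2)[C@@H](O[Si](C)(C)C(C)(C)C)C3)O[C@H]1c1ccc(OCc2ccccc2)cc1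
F4 | step 5 | (E)-3-[4-(benzyloxy)phenyl]-1-[2,4,6-tris(benzyloxy)phenyl]prop-2-en-1-one | O=C(/C=C/c1ccc(OCc2ccccc2)cc1)c1c(OCc2ccccc2)cc(OCc2ccccc2)cc1OCc1ccccc1
F5 | step 5 | erythro-2,3-dibromo-3-[4-(benzyloxy)phenyl]-1-[2,4,6-tris(benzyloxy)phenyl]propan-1-one (racemic; the 2R,3S enantiomer is drawn) | O=C([C@@H](Br)[C@@H](Br)c1ccc(OCc2ccccc2)cc1)c1c(OCc2ccccc2)cc(OCc2ccccc2)cc1OCc1ccccc1
F6 | step 5 | (Z)-2-bromo-3-[4-(benzyloxy)phenyl]-1-[2,4,6-tris(benzyloxy)phenyl]prop-2-en-1-one | O=C(/C(Br)=C/c1ccc(OCc2ccccc2)cc1)c1c(OCc2ccccc2)cc(OCc2ccccc2)cc1OCc1ccccc1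
F7 | step 5 | 3,5,7,4′-tetra-O-TBS-afzelechin-8-boronic acid pinacol ester | CC(C)(C)[Si](C)(C)Oc1cc(O[Si](C)(C)C(C)(C)C)c2C[C@H](O[Si](C)(C)C(C)(C)C)[C@@H](c3ccc(O[Si](C)(C)C(C)(C)C)cc3)Oc2c1B1OC(C)(C)C(C)(C)O1
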